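All runs were computed for an exercise; noise was put on by code.

Turn percentages into concentrations before believing any curve.

| flask | acidic substrate | free base | solid electrophile | remark | time |
|---|---|---|---|---|---|
| red | 0.039 M (in portions, 2) | 0.055 M | 0.075 M | run made earlier; portions every 1.5 min |  |
| blue | 0.072 M (in portions, 2) | 0.055 M | 0.075 M | run made earlier; portions every 1.5 min |  |
| amber | 0.11 M (in portions, 2) | 0.055 M | 0.075 M | run made earlier; portions every 1.5 min |  |
| midnight | 0.050 M (in portions, 2) | 0.0550 M | 0.0750 M | the portions of acidic substrate follow each other after 1.5 min, the first at the start | 3.0 min |
| spring | 0.080 M (in portions, 2) | 0.0550 M | 0.0750 M | the portions of acidic substrate follow each other after 1.5 min, the first at the start | 3.0 min |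
| summer | 0.12 M (in portions, 2) | 0.0550 M | 0.0750 M | the portions of acidic substrate follow each other after 1.5 min, the first at the start | 3.0 min |

| red: time / s | red: product / % | blue: time / s | blue: product / % | amber: time / s | amber: product / % |
|---|---|---|---|---|---|
| 25.0 | 15.8 | 10.0 | 3.7 | 10.0 | 1.7 |
| 50.0 | 33.4 | 20.0 | 8.4 | 20.0 | 4.2 |
| 80.0 | 46.5 | 40.0 | 15.6 | 40.0 | 10.7 |
| 90.0 | 49.1 | 60.0 | 24.0 | 60.0 | 16.4 |
| 120 | 78.2 | 120 | 46.6 | 120 | 31.8 |

(scatter of a reading: 0.5 percentage points)

- at the start none of the solid electrophile is in solution
- "hardly changes" means that all values lie within two and a half points (for a concentration: within two and a half percent of the largest)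

1. amount of product at the end, in percent of the acidic substrate charged for midnight, spring, summer, in this order
2. the shape of the row from first to last (falls, then rises / hardly changes / falls all the way / rises, then falls / rises all the way)

At 120 s the blue run holds 0.0336 M of product and the amber run 0.0350 M, although amber carries more acidic substrate. Product concentration in these two runs therefore reaches nearly one level, which points to the dissolution of solid electrophile as the rate-limiting step in blue and amber. The two runs together give 2.86 × 10⁻⁴ M/s: this is the delivery rate, the product concentration gained per unit time while substrate and base last.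

Over 3.0 min the delivery rate gives an estimated delivered amount of 0.0514 M, which is less than the free base charge of 0.0550 M. In midnight the estimated amount exceeds the charge of 0.050 M, so my reckoning puts midnight near its whole charge. The same estimate gives 64.2% in spring and 42.8% in summer, and the row falls.

The forecast gave 90%, 60% and 40%, a row that falls all the way, holding that “the rate is limited by dissolution of the electrophile”.

The flasks give 88.8%, 61.2% and 42.0%, a row that falls all the way.

    acidic substrate + free base ⇌ protonated base + anion, settled at all times (K = 0.781)
    electrophile + anion → product (k = 32.9 /M/s)
    solid electrophile ⇌ electrophile, rate k3*(cs3 - [electrophile]) while solid is left; crystals form when [electrophile] > cs3 (solubility = 17.0 mM, k = 0.0182 /s)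

At 3.00 min midnight makes electrophile 1.64 times as fast as it uses it, each step taken net, and 0.00499 M of electrophile stands in solution beside 0.0444 M of product, a sum of 0.0494 M against the estimated 0.0514 M. Summer at that time holds 0.00256 M of electrophile and 0.0504 M of product, a sum of 0.0529 M, more than the same estimate, with product at 42.0%.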